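**Retrosynthetic overview**

1. Amaurone B ⇐ tetraol 34 (the two secondary hydroxyls are acetylated last) ⇐ silyl-protected triene 33. C11=C12 is cut by aldol–dehydration with the lithiated 2-ethyl γ-pyrone 29; C9=C10 and C7=C8 are cut by Wittig olefinations back to ring aldehyde 12.
2. Feature used: in the carbocycle (C1 bears the chain through C7; C2 CHMe; C3 C(Me)OH; C4 CHOAc; C5 C(Me)OH; C6 CHOAc) C7 is an aldehyde-level carbon on C1, cis to the C2 methyl and trans to the C6 oxygen, and the cis C3/C4 diol can be carried as a C3=C4 alkene. That is a cyclohex-3-ene-1-carbaldehyde.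
3. Key disconnection: C1–C2, by Claisen rearrangement of the all-cis 2-[(E)-but-2-en-2-yl]-3,4-dihydro-2H-pyran 11 (pyran C2/C3/C4/C5/C6 = C4/C5/C6/C1/C7). The C3 and C4 oxygens then come from osmylation directed by the C5 hydroxyl.
4. 11 ⇐ pyranone 4 (hydroxylation, methylation, Luche reduction, two silylations) ⇐ tiglaldehyde 1 + silyloxydiene 2 by catalytic asymmetric hetero-Diels–Alder reaction.
5. Ring order: dihydropyranone (step 1), then the carbocycle at the expense of the pyran (step 7). The γ-pyrone is made separately (steps 15–17) and joined in step 18.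

Key step: step 7

Assumption: the (R)-BINOL/Ti(OiPr)4 catalyst is taken to deliver the diene to the Re face of tiglaldehyde (2R pyranone); should the sense prove opposite, (S)-BINOL is used.

**Route**

Step 1
Reactants: 1 (E)-2-methylbut-2-enal (tiglaldehyde); 2 (E)-1-methoxy-3-(trimethylsilyloxy)buta-1,3-diene
Product: 4 (2R)-2-[(E)-but-2-en-2-yl]-2,3-dihydro-4H-pyran-4-one, via silylated aldol adduct 3 (not isolated)
Conditions: Ti(OiPr)4 (10 mol%), (R)-BINOL (20 mol%), CF3CO2H (cat.), 4 Å MS, Et2O, −20 °C; then CF3CO2H, CH2Cl2, 0 °C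
Reagents that add atoms: none
Why: Keck-type catalytic asymmetric hetero-Diels–Alder reaction run as a Mukaiyama aldol addition of the diene terminus to the Re face of the titanium-bound aldehyde, after which acid closes the pyranone by oxa-Michael addition with loss of methanol and the silyl group, setting pyran C2 (later C4) as R.

Step 2
Reactants: 4 (2R)-2-[(E)-but-2-en-2-yl]-2,3-dihydro-4H-pyran-4-one
Product: 6 (2S,3S)-2-[(E)-but-2-en-2-yl]-3-hydroxy-2,3-dihydro-4H-pyran-4-one, via potassium enolate 5 (not isolated)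
Conditions: KN(SiMe3)2, THF, −78 °C; then 2-(phenylsulfonyl)-3-phenyloxaziridine, −78 °C; AcOH
Reagents that add atoms: 2-(phenylsulfonyl)-3-phenyloxaziridine (Davis oxaziridine), O=S(=O)(c1ccccc1)N1OC1c1ccccc1
Why: Davis enolate hydroxylation: the vinylogous ester can only be deprotonated at pyran C3, the oxaziridine leaves both alkenes alone, and the hydroxyl should enter mainly anti to the butenyl group, although this centre is set again in step 4 so either epimer serves.

Step 3
Reactants: 6 (2S,3S)-2-[(E)-but-2-en-2-yl]-3-hydroxy-2,3-dihydro-4H-pyran-4-one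
Product: 7 (2S,3S)-2-[(E)-but-2-en-2-yl]-3-(triethylsilyloxy)-2,3-dihydro-4H-pyran-4-one
Conditions: TESCl, imidazole, DMF, 0 °C to rt
Reagents that add atoms: chlorotriethylsilane, CC[Si](Cl)(CC)CC
Why: Routine silylation of a secondary α-hydroxy ketone; triethylsilyl is chosen because it can later be taken off the tertiary oxygen while a tert-butyldimethylsilyl ether stays.

Step 4
Reactants: 7 (2S,3S)-2-[(E)-but-2-en-2-yl]-3-(triethylsilyloxy)-2,3-dihydro-4H-pyran-4-one
Product: 9 (2S,3R)-2-[(E)-but-2-en-2-yl]-3-methyl-3-(triethylsilyloxy)-2,3-dihydro-4H-pyran-4-one, via lithium enolate 8 (not isolated)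
Conditions: LiN(iPr)2, THF, −78 °C; then MeI, DMPU, −78 to −40 °C
Reagents that add atoms: iodomethane, CI
Why: Enolate C-alkylation: in the fully substituted silyloxy enolate, allylic 1,2-strain turns the butenyl group pseudoaxial, so iodomethane attacks the other face and the methyl ends trans, the silyloxy group cis, to the butenyl group (this sets C5).

Step 5
Reactants: 9 (2S,3R)-2-[(E)-but-2-en-2-yl]-3-methyl-3-(triethylsilyloxy)-2,3-dihydro-4H-pyran-4-one
Product: 10 (2S,3S,4S)-2-[(E)-but-2-en-2-yl]-3-methyl-3-(triethylsilyloxy)-3,4-dihydro-2H-pyran-4-ol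
Conditions: NaBH4, CeCl3·7H2O, MeOH, −78 °C
Reagents that add atoms: none
Why: Luche 1,2-reduction: with the butenyl group equatorial the pyran C3 silyloxy group is axial, hydride comes from the opposite face, and the new hydroxyl (C6) ends cis to both the silyloxy and the butenyl group, the galactal-type outcome known for cis-2,3-substituted dihydropyranones.

Step 6
Reactants: 10 (2S,3S,4S)-2-[(E)-but-2-en-2-yl]-3-methyl-3-(triethylsilyloxy)-3,4-dihydro-2H-pyran-4-ol
Product: 11 (2S,3R,4S)-2-[(E)-but-2-en-2-yl]-4-(tert-butyldimethylsilyloxy)-3-methyl-3-(triethylsilyloxy)-3,4-dihydro-2H-pyran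
Conditions: TBSOTf, 2,6-lutidine, CH2Cl2, −78 °C
Reagents that add atoms: tert-butyldimethylsilyl triflate, CC(C)(C)[Si](C)(C)OS(=O)(=O)C(F)(F)F
Why: Silylation of the hindered allylic alcohol with a silyl triflate under amine buffering, cold enough that the acid-sensitive glycal-type enol ether is not ionised.

Step 7
Reactants: 11 (2S,3R,4S)-2-[(E)-but-2-en-2-yl]-4-(tert-butyldimethylsilyloxy)-3-methyl-3-(triethylsilyloxy)-3,4-dihydro-2H-pyran
Product: 12 (1R,2S,5R,6S)-6-(tert-butyldimethylsilyloxy)-2,3,5-trimethyl-5-(triethylsilyloxy)cyclohex-3-ene-1-carbaldehyde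
Conditions: degassed PhMe, Et3N (trace), BHT (cat.), base-washed sealed tube, 200 °C
Reagents that add atoms: none
Why: On heating, the allyl vinyl ether C2=C3–C4–O–C7=C1 built into the pyran undergoes a concerted [3,3]-sigmatropic (Claisen) shift: enol-ether carbon C1 bonds to the butenyl terminus C2, the C4–O bond breaks and C7 leaves the ring as a formyl group, whose C=O bond makes the step irreversible. The closest known reaction is the thermal rearrangement of 2-alkenyl-3,4-dihydro-2H-pyrans and C-vinyl glycals to cyclohex-3-enecarbaldehydes, of which this is a more hindered member (trisubstituted terminus beside the quaternary C5). The six-membered carbocycle closes by C1–C2 bond formation across the pyran between its 1,4-related carbons, and because C5–C6 bridges the six reacting atoms only a boat (bicyclo[2.2.2]-like) transition state is possible. C1 is set by the substrate, since the new bond must form on the pyran face that carries the butenyl group and that group is cis to the C6 silyloxy group, so the formyl carbon ends trans to C6–O; C2 is set by the E alkene, whose terminal methyl points away from the bridge in the boat and ends cis to the formyl group. C5 and C6 take no part and keep their configuration. The step needs only this diastereocontrol and survival of the allylic silyl ether, which the enforced boat, the all-cis substitution and neutral, acid-free conditions should secure.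

Step 8
Reactants: 12 (1R,2S,5R,6S)-6-(tert-butyldimethylsilyloxy)-2,3,5-trimethyl-5-(triethylsilyloxy)cyclohex-3-ene-1-carbaldehyde; 13 ethyl 2-(triphenylphosphoranylidene)propanoate
Product: 14 ethyl (E)-3-[6-(tert-butyldimethylsilyloxy)-2,3,5-trimethyl-5-(triethylsilyloxy)cyclohex-3-en-1-yl]-2-methylprop-2-enoate (ring configuration of 12)
Conditions: PhMe, 90 °C
Reagents that add atoms: none
Why: Wittig reaction with a stabilised ylide gives the E trisubstituted enoate (C7=C8) under neutral conditions, so C1 should not epimerise and the β-silyloxy group should not eliminate.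

Step 9
Reactants: 14 ethyl (E)-3-[6-(tert-butyldimethylsilyloxy)-2,3,5-trimethyl-5-(triethylsilyloxy)cyclohex-3-en-1-yl]-2-methylprop-2-enoate
Product: 15 ethyl (E)-3-[6-(tert-butyldimethylsilyloxy)-5-hydroxy-2,3,5-trimethylcyclohex-3-en-1-yl]-2-methylprop-2-enoate
Conditions: HF·pyridine, pyridine, THF, 0 °C
Reagents that add atoms: none
Why: Selective fluoride desilylation: a triethylsilyl ether is cleaved far faster than the hindered secondary tert-butyldimethylsilyl ether, which frees only the C5 hydroxyl.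

Step 10
Reactants: 15 ethyl (E)-3-[6-(tert-butyldimethylsilyloxy)-5-hydroxy-2,3,5-trimethylcyclohex-3-en-1-yl]-2-methylprop-2-enoate
Product: 17 ethyl (E)-3-[6-(tert-butyldimethylsilyloxy)-3,4,5-trihydroxy-2,3,5-trimethylcyclohexyl]-2-methylprop-2-enoate (all four ring oxygens cis), via osmate ester 16 (not isolated)
Conditions: OsO4 (1.05 equiv), TMEDA, CH2Cl2, −78 °C; then aq. Na2SO3, THF, 60 °C
Reagents that add atoms: osmium tetroxide, O=[Os](=O)(=O)=O
Why: Donohoe hydrogen-bond-directed dihydroxylation: the OsO4·TMEDA complex is held by the C5 hydroxyl and adds to the C3=C4 face syn to it, which is also the face free of the C2 and C5 methyl groups, setting C3 and C4, while the electron-poor, undirected enoate alkene should not react.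

Step 11
Reactants: 17 ethyl (E)-3-[6-(tert-butyldimethylsilyloxy)-3,4,5-trihydroxy-2,3,5-trimethylcyclohexyl]-2-methylprop-2-enoate
Product: 18 ethyl (E)-3-[6-(tert-butyldimethylsilyloxy)-2,3,5-trimethyl-3,4,5-tris(trimethylsilyloxy)cyclohexyl]-2-methylprop-2-enoate
Conditions: TMSOTf (excess), 2,6-lutidine, CH2Cl2, −78 to 0 °C
Reagents that add atoms: trimethylsilyl triflate, C[Si](C)(C)OS(=O)(=O)C(F)(F)F
Why: Exhaustive silylation with the small, very reactive silyl triflate caps the two tertiary and the flanked secondary hydroxyl in one operation, and these hindered trimethylsilyl ethers should last through the neutral and basic steps that follow.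

Step 12
Reactants: 18 ethyl (E)-3-[6-(tert-butyldimethylsilyloxy)-2,3,5-trimethyl-3,4,5-tris(trimethylsilyloxy)cyclohexyl]-2-methylprop-2-enoate
Product: 19 (E)-3-[6-(tert-butyldimethylsilyloxy)-2,3,5-trimethyl-3,4,5-tris(trimethylsilyloxy)cyclohexyl]-2-methylprop-2-en-1-ol
Conditions: iBu2AlH, CH2Cl2, −78 °C; aq. potassium sodium tartrate
Reagents that add atoms: none
Why: Aluminium hydride 1,2-reduction of the enoate to the allylic alcohol, with a neutral tartrate work-up that spares the silyl ethers.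

Step 13
Reactants: 19 (E)-3-[6-(tert-butyldimethylsilyloxy)-2,3,5-trimethyl-3,4,5-tris(trimethylsilyloxy)cyclohexyl]-2-methylprop-2-en-1-ol; 20 N-methoxy-N-methyl-2-(triphenylphosphoranylidene)acetamide
Product: 22 (2E,4E)-N-methoxy-N,4-dimethyl-5-[6-(tert-butyldimethylsilyloxy)-2,3,5-trimethyl-3,4,5-tris(trimethylsilyloxy)cyclohexyl]penta-2,4-dienamide, via enal 21 (not isolated)
Conditions: MnO2, PhMe, 80 °C
Reagents that add atoms: none
Why: Tandem oxidation–Wittig process: MnO2 oxidises the allylic alcohol and the enal is trapped at once by the stabilised amide ylide, giving the E C9=C10 bond without a second homologation.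

Step 14
Reactants: 22 (2E,4E)-N-methoxy-N,4-dimethyl-5-[6-(tert-butyldimethylsilyloxy)-2,3,5-trimethyl-3,4,5-tris(trimethylsilyloxy)cyclohexyl]penta-2,4-dienamide
Product: 23 (2E,4E)-4-methyl-5-[6-(tert-butyldimethylsilyloxy)-2,3,5-trimethyl-3,4,5-tris(trimethylsilyloxy)cyclohexyl]penta-2,4-dienal
Conditions: iBu2AlH, THF, −78 °C
Reagents that add atoms: none
Why: Weinreb amide reduction stops at the chelated hemiaminal, which releases the dienal only on work-up.

Step 15
Reactants: 24 methyl 2-methyl-3-oxopentanoate; 25 N-methoxy-N-methylpropanamide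
Product: 27 methyl 2,4-dimethyl-3,5-dioxoheptanoate, via keto ester dianion 26 (not isolated)
Conditions: NaH, THF, 0 °C; n-BuLi, 0 °C; then 25, −78 to 0 °C; aq. HCl
Reagents that add atoms: none
Why: γ-Acylation of a β-keto ester dianion (Huckin–Weiler type) at its more basic terminal carbon, with the Weinreb amide adduct holding until work-up so that neither over-addition nor proton quench occurs.

Step 16
Reactants: 27 methyl 2,4-dimethyl-3,5-dioxoheptanoate
Product: 28 6-ethyl-4-hydroxy-3,5-dimethyl-2H-pyran-2-one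
Conditions: DBU, PhMe, 110 °C
Reagents that add atoms: none
Why: Base-mediated enol lactonisation of the 3,5-dioxo ester with loss of methanol, driven by formation of the conjugated pyranone.

Step 17
Reactants: 28 6-ethyl-4-hydroxy-3,5-dimethyl-2H-pyran-2-one
Product: 29 2-ethyl-6-methoxy-3,5-dimethyl-4H-pyran-4-one
Conditions: MeOTf, CH2Cl2, rt; aq. NaHCO3
Reagents that add atoms: methyl triflate, COS(=O)(=O)C(F)(F)F
Why: O-Methylation with a hard methylating agent occurs at the lactone carbonyl oxygen, and loss of the hydroxyl proton then gives the 2-methoxy-4-pyranone, not the 4-methoxy-2-pyranone.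

Step 18
Reactants: 29 2-ethyl-6-methoxy-3,5-dimethyl-4H-pyran-4-one; 23 (2E,4E)-4-methyl-5-[6-(tert-butyldimethylsilyloxy)-2,3,5-trimethyl-3,4,5-tris(trimethylsilyloxy)cyclohexyl]penta-2,4-dienal
Product: 31 2-[(4E,6E)-3-hydroxy-6-methyl-7-[6-(tert-butyldimethylsilyloxy)-2,3,5-trimethyl-3,4,5-tris(trimethylsilyloxy)cyclohexyl]hepta-4,6-dien-2-yl]-6-methoxy-3,5-dimethyl-4H-pyran-4-one (mixture at the two new centres), via lithiated pyrone 30 (not isolated)
Conditions: LiN(SiMe3)2, THF, −78 °C; then 23, −78 °C; AcOH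
Reagents that add atoms: none
Why: Vinylogous aldol addition: the γ-pyrone is deprotonated only at the CH2 of its 2-ethyl group and the lithium dienolate adds 1,2 to the dienal, forming C11–C12 with two stereocentres that are removed in the next step.

Step 19
Reactants: 31 aldol adduct (as in step 18)
Product: 33 2-[(2E,4E,6E)-6-methyl-7-[6-(tert-butyldimethylsilyloxy)-2,3,5-trimethyl-3,4,5-tris(trimethylsilyloxy)cyclohexyl]hepta-2,4,6-trien-2-yl]-6-methoxy-3,5-dimethyl-4H-pyran-4-one, via mesylate 32 (not isolated)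
Conditions: MsCl, Et3N, CH2Cl2, 0 °C; then DBU, rt
Reagents that add atoms: none
Why: Mesylation followed by E1cB-type elimination, the proton at C12 being acidified by the pyrone, gives the fully conjugated C11=C12 alkene as the more stable E isomer (pyrone trans to C10) from both aldol diastereomers.

Step 20
Reactants: 33 silyl-protected triene (as in step 19)
Product: 34 2-[(2E,4E,6E)-6-methyl-7-(3,4,5,6-tetrahydroxy-2,3,5-trimethylcyclohexyl)hepta-2,4,6-trien-2-yl]-6-methoxy-3,5-dimethyl-4H-pyran-4-one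
Conditions: HF·pyridine, pyridine, THF, 0 °C to rt, dark
Reagents that add atoms: none
Why: Global fluoride desilylation under buffered conditions removes the three trimethylsilyl groups and the tert-butyldimethylsilyl group without harming the triene or the methoxypyrone.

Step 21
Reactants: 34 tetraol (as in step 20)
Product: 35 Amaurone B
Conditions: Ac2O, pyridine, DMAP (cat.), CH2Cl2, 0 °C to rt
Reagents that add atoms: acetic anhydride, CC(=O)OC(C)=O
Why: Chemoselective acylation: the two secondary hydroxyls (C4, C6) are esterified while the two tertiary hydroxyls (C3, C5) are too hindered to react under these conditions.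

**Compound list**

1 | (E)-2-methylbut-2-enal (tiglaldehyde) | C/C=C(\C)C=O | starting material
2 | (E)-1-methoxy-3-(trimethylsilyloxy)buta-1,3-diene | CO/C=C/C(=C)O[Si](C)(C)C | starting material
3 | (5R,1E,6E)-1-methoxy-6-methyl-5-(trimethylsilyloxy)octa-1,6-dien-3-one (not isolated) | CO/C=C/C(=O)C[C@@H](O[Si](C)(C)C)/C(C)=C/C | intermediate
4 | (2R)-2-[(E)-but-2-en-2-yl]-2,3-dihydro-4H-pyran-4-one | C1=CC(=O)C[C@H](/C(C)=C/C)O1 | intermediate
5 | potassium enolate of 4 (not isolated) | C1=CC(O[K])=C[C@H](/C(C)=C/C)O1 | intermediate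
6 | (2S,3S)-2-[(E)-but-2-en-2-yl]-3-hydroxy-2,3-dihydro-4H-pyran-4-one (hydroxyl trans to butenyl) | C1=CC(=O)[C@@H](O)[C@H](/C(C)=C/C)O1 | intermediate
7 | (2S,3S)-2-[(E)-but-2-en-2-yl]-3-(triethylsilyloxy)-2,3-dihydro-4H-pyran-4-one | C1=CC(=O)[C@@H](O[Si](CC)(CC)CC)[C@H](/C(C)=C/C)O1 | intermediate
8 | lithium enolate of 7 (not isolated) | C1=CC(O[Li])=C(O[Si](CC)(CC)CC)[C@H](/C(C)=C/C)O1 | intermediate
9 | (2S,3R)-2-[(E)-but-2-en-2-yl]-3-methyl-3-(triethylsilyloxy)-2,3-dihydro-4H-pyran-4-one (silyloxy cis to butenyl) | C1=CC(=O)[C@](C)(O[Si](CC)(CC)CC)[C@H](/C(C)=C/C)O1 | intermediate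
10 | (2S,3S,4S)-2-[(E)-but-2-en-2-yl]-3-methyl-3-(triethylsilyloxy)-3,4-dihydro-2H-pyran-4-ol (butenyl, silyloxy, hydroxyl all cis) | C1=C[C@H](O)[C@](C)(O[Si](CC)(CC)CC)[C@H](/C(C)=C/C)O1 | intermediate
11 | (2S,3R,4S)-2-[(E)-but-2-en-2-yl]-4-(tert-butyldimethylsilyloxy)-3-methyl-3-(triethylsilyloxy)-3,4-dihydro-2H-pyran (butenyl and both oxygens cis) | C1=C[C@H](O[Si](C)(C)C(C)(C)C)[C@](C)(O[Si](CC)(CC)CC)[C@H](/C(C)=C/C)O1 | intermediate
12 | (1R,2S,5R,6S)-6-(tert-butyldimethylsilyloxy)-2,3,5-trimethyl-5-(triethylsilyloxy)cyclohex-3-ene-1-carbaldehyde | O=C[C@@H]1[C@H](C)C(C)=C[C@@](C)(O[Si](CC)(CC)CC)[C@H]1O[Si](C)(C)C(C)(C)C | intermediate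
13 | ethyl 2-(triphenylphosphoranylidene)propanoate | CCOC(=O)C(C)=P(c1ccccc1)(c1ccccc1)c1ccccc1 | starting material
14 | ethyl (E)-2-methyl-3-[ring of 12]prop-2-enoate | CCOC(=O)/C(C)=C/[C@@H]1[C@H](C)C(C)=C[C@@](C)(O[Si](CC)(CC)CC)[C@H]1O[Si](C)(C)C(C)(C)C | intermediate
15 | ethyl (E)-3-[6-(tert-butyldimethylsilyloxy)-5-hydroxy-2,3,5-trimethylcyclohex-3-en-1-yl]-2-methylprop-2-enoate | CCOC(=O)/C(C)=C/[C@@H]1[C@H](C)C(C)=C[C@@](C)(O)[C@H]1O[Si](C)(C)C(C)(C)C | intermediate
16 | C3,C4 osmate ester of 15, hexavalent osmium chelated by TMEDA (not isolated) | CCOC(=O)/C(C)=C/[C@@H]1[C@H](C)[C@@](C)(O3)[C@@H](O[Os-2]34(=O)(=O)[N+](C)(C)CC[N+]4(C)C)[C@@](C)(O)[C@H]1O[Si](C)(C)C(C)(C)C | intermediate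
17 | ethyl (E)-3-[6-(tert-butyldimethylsilyloxy)-3,4,5-trihydroxy-2,3,5-trimethylcyclohexyl]-2-methylprop-2-enoate (four ring oxygens cis) | CCOC(=O)/C(C)=C/[C@@H]1[C@H](C)[C@@](C)(O)[C@@H](O)[C@@](C)(O)[C@H]1O[Si](C)(C)C(C)(C)C | intermediate
18 | tris(trimethylsilyl) ether of 17 | CCOC(=O)/C(C)=C/[C@@H]1[C@H](C)[C@@](C)(O[Si](C)(C)C)[C@@H](O[Si](C)(C)C)[C@@](C)(O[Si](C)(C)C)[C@H]1O[Si](C)(C)C(C)(C)C | intermediate
19 | (E)-2-methyl-3-[ring of 18]prop-2-en-1-ol | OC/C(C)=C/[C@@H]1[C@H](C)[C@@](C)(O[Si](C)(C)C)[C@@H](O[Si](C)(C)C)[C@@](C)(O[Si](C)(C)C)[C@H]1O[Si](C)(C)C(C)(C)C | intermediate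
20 | N-methoxy-N-methyl-2-(triphenylphosphoranylidene)acetamide | CON(C)C(=O)C=P(c1ccccc1)(c1ccccc1)c1ccccc1 | starting material
21 | (E)-2-methyl-3-[ring of 18]prop-2-enal (not isolated) | O=C/C(C)=C/[C@@H]1[C@H](C)[C@@](C)(O[Si](C)(C)C)[C@@H](O[Si](C)(C)C)[C@@](C)(O[Si](C)(C)C)[C@H]1O[Si](C)(C)C(C)(C)C | intermediate
22 | (2E,4E)-N-methoxy-N,4-dimethyl-5-[ring of 18]penta-2,4-dienamide | CON(C)C(=O)/C=C/C(C)=C/[C@@H]1[C@H](C)[C@@](C)(O[Si](C)(C)C)[C@@H](O[Si](C)(C)C)[C@@](C)(O[Si](C)(C)C)[C@H]1O[Si](C)(C)C(C)(C)C | intermediate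
23 | (2E,4E)-4-methyl-5-[ring of 18]penta-2,4-dienal | O=C/C=C/C(C)=C/[C@@H]1[C@H](C)[C@@](C)(O[Si](C)(C)C)[C@@H](O[Si](C)(C)C)[C@@](C)(O[Si](C)(C)C)[C@H]1O[Si](C)(C)C(C)(C)C | intermediate
24 | methyl 2-methyl-3-oxopentanoate | CCC(=O)C(C)C(=O)OC | starting material
25 | N-methoxy-N-methylpropanamide | CCC(=O)N(C)OC | starting material
26 | sodium lithium dianion of 24 (not isolated) | CC=C(O[Li])C(C)=C(OC)O[Na] | intermediate
27 | methyl 2,4-dimethyl-3,5-dioxoheptanoate (stereoisomer and tautomer mixture) | CCC(=O)C(C)C(=O)C(C)C(=O)OC | intermediate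
28 | 6-ethyl-4-hydroxy-3,5-dimethyl-2H-pyran-2-one | CCc1oc(=O)c(C)c(O)c1C | intermediate
29 | 2-ethyl-6-methoxy-3,5-dimethyl-4H-pyran-4-one | CCc1oc(OC)c(C)c(=O)c1C | intermediate
30 | lithium dienolate of 29 (not isolated) | CC=C1OC(OC)=C(C)C(O[Li])=C1C | intermediate
31 | aldol adduct, C11 hydroxyl and C12 methyl as a diastereomer mixture | COc1oc(C(C)C(O)/C=C/C(C)=C/[C@@H]2[C@H](C)[C@@](C)(O[Si](C)(C)C)[C@@H](O[Si](C)(C)C)[C@@](C)(O[Si](C)(C)C)[C@H]2O[Si](C)(C)C(C)(C)C)c(C)c(=O)c1C | intermediate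
32 | C11 mesylate of 31 (not isolated) | COc1oc(C(C)C(OS(C)(=O)=O)/C=C/C(C)=C/[C@@H]2[C@H](C)[C@@](C)(O[Si](C)(C)C)[C@@H](O[Si](C)(C)C)[C@@](C)(O[Si](C)(C)C)[C@H]2O[Si](C)(C)C(C)(C)C)c(C)c(=O)c1C | intermediate
33 | silyl-protected (2E,4E,6E)-triene pyrone | COc1oc(/C(C)=C/C=C/C(C)=C/[C@@H]2[C@H](C)[C@@](C)(O[Si](C)(C)C)[C@@H](O[Si](C)(C)C)[C@@](C)(O[Si](C)(C)C)[C@H]2O[Si](C)(C)C(C)(C)C)c(C)c(=O)c1C | intermediate
34 | tetraol (bis-deacetyl Amaurone B) | COc1oc(/C(C)=C/C=C/C(C)=C/[C@@H]2[C@H](C)[C@@](C)(O)[C@@H](O)[C@@](C)(O)[C@H]2O)c(C)c(=O)c1C | intermediate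
35 | Amaurone B | COc1oc(/C(C)=C/C=C/C(C)=C/[C@@H]2[C@H](C)[C@@](C)(O)[C@@H](OC(C)=O)[C@@](C)(O)[C@H]2OC(C)=O)c(C)c(=O)c1C | target

**Step count**

Total: 21 steps. Longest linear sequence: 18 steps (steps 1–14 and 18–21); the pyrone branch is steps 15–17.

**Steps most likely to fail, with fallbacks**

Step 7 (Claisen rearrangement). The boat transition state has to seat a trisubstituted alkene terminus next to the quaternary C5. It may be reached only at temperatures where the allylic silyl ether ionises or eliminates, or where the new aldehyde epimerises at C1. The fallback keeps the same bond but moves to the ester oxidation level, where the lactone-enolate (Ireland-type) Claisen ring contraction of 6-alkenyl δ-lactones runs far cooler. It sets out from 11.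
- Mild hydration of the enol ether (Ph3P·HBr cat., THF/H2O) gives the 2-deoxy lactol F1.
- Oxidation (Pr4N[RuO4], NMO) gives the δ-lactone F2.
- LiN(SiMe3)2 with TMSCl/Et3N already present at −78 °C gives the cyclic silyl ketene acetal F3. The β-silyloxy group is equatorial and poorly aligned for elimination, and the internal quench traps the enolate.
- Warming in toluene to about 90 °C takes F3 through the same boat to the trimethylsilyl ester F4, which aqueous work-up hydrolyses to the carboxylic acid F5.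
- MeNH(OMe)·HCl with EDC·HCl gives the Weinreb amide F6, and iBu2AlH at −78 °C comes back to the route at 12.

Step 4 (enolate methylation). The silyl group may migrate between the two enediolate oxygens, the enolate may be methylated on oxygen or open the ring by β-elimination, or the facial selectivity may be poor. The fallback makes the tertiary carbinol by carbonyl addition instead. It sets out from 7.
- Luche reduction gives the alcohol F7, with the hydroxyl cis to the butenyl group by axial hydride attack on the diequatorial conformer.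
- TBSOTf/2,6-lutidine gives the bis-silyl ether F8.
- HF·pyridine removes the secondary triethylsilyl group selectively to give the alcohol F9.
- Buffered Dess–Martin oxidation gives the pyran-3-one F10.
- MeLi/CeCl3 at −78 °C adds from the face opposite to the cis butenyl and silyloxy groups to give the tertiary alcohol F11.
- TESOTf/2,6-lutidine comes back to the route at 11.

Step 10 (directed dihydroxylation). Osmylation of the hindered trisubstituted ring alkene may be slow enough for the reagent to attack the enoate alkene, and hydrolysis of the hindered osmate ester may stall. The fallback removes the competing alkene by osmylating before the olefination. It sets out from 12.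
- NaBH4 in MeOH gives the primary alcohol F12.
- HF·pyridine gives the diol F13.
- OsO4·TMEDA gives, through the osmate ester F14, the tetraol F15.
- TMSOTf/2,6-lutidine gives the tetrakis(trimethylsilyl) ether F16.
- Swern conditions ((COCl)2, DMSO, Et3N) oxidise the primary trimethylsilyl ether directly, a known selective oxidation of primary silyl ethers, to the aldehyde F17.
- Wittig reaction with 13 comes back to the route at 18.

**Further compounds**

F1 | step 7 | 2-deoxy lactol from 11 (anomer mixture) | OC1C[C@H](O[Si](C)(C)C(C)(C)C)[C@](C)(O[Si](CC)(CC)CC)[C@H](/C(C)=C/C)O1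
F2 | step 7 | 6-[(E)-but-2-en-2-yl]-4-(tert-butyldimethylsilyloxy)-5-methyl-5-(triethylsilyloxy)tetrahydro-2H-pyran-2-one (all cis) | O=C1C[C@H](O[Si](C)(C)C(C)(C)C)[C@](C)(O[Si](CC)(CC)CC)[C@H](/C(C)=C/C)O1
F3 | step 7 | cyclic trimethylsilyl ketene acetal of F2 | C[Si](C)(C)OC1=C[C@H](O[Si](C)(C)C(C)(C)C)[C@](C)(O[Si](CC)(CC)CC)[C@H](/C(C)=C/C)O1
F4 | step 7 | trimethylsilyl ester of F5 | C[Si](C)(C)OC(=O)[C@@H]1[C@H](C)C(C)=C[C@@](C)(O[Si](CC)(CC)CC)[C@H]1O[Si](C)(C)C(C)(C)C
F5 | step 7 | 6-(tert-butyldimethylsilyloxy)-2,3,5-trimethyl-5-(triethylsilyloxy)cyclohex-3-ene-1-carboxylic acid (configuration of 12) | OC(=O)[C@@H]1[C@H](C)C(C)=C[C@@](C)(O[Si](CC)(CC)CC)[C@H]1O[Si](C)(C)C(C)(C)C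
F6 | step 7 | N-methoxy-N-methyl amide of F5 | CON(C)C(=O)[C@@H]1[C@H](C)C(C)=C[C@@](C)(O[Si](CC)(CC)CC)[C@H]1O[Si](C)(C)C(C)(C)C
F7 | step 4 | 2-[(E)-but-2-en-2-yl]-3-(triethylsilyloxy)-3,4-dihydro-2H-pyran-4-ol (hydroxyl cis to butenyl, trans to silyloxy) | C1=C[C@H](O)[C@@H](O[Si](CC)(CC)CC)[C@H](/C(C)=C/C)O1
F8 | step 4 | tert-butyldimethylsilyl ether of F7 | C1=C[C@H](O[Si](C)(C)C(C)(C)C)[C@@H](O[Si](CC)(CC)CC)[C@H](/C(C)=C/C)O1
F9 | step 4 | 2-[(E)-but-2-en-2-yl]-4-(tert-butyldimethylsilyloxy)-3,4-dihydro-2H-pyran-3-ol | C1=C[C@H](O[Si](C)(C)C(C)(C)C)[C@@H](O)[C@H](/C(C)=C/C)O1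
F10 | step 4 | 2-[(E)-but-2-en-2-yl]-4-(tert-butyldimethylsilyloxy)-2H-pyran-3(4H)-one (substituents cis) | C1=C[C@H](O[Si](C)(C)C(C)(C)C)C(=O)[C@H](/C(C)=C/C)O1
F11 | step 4 | 2-[(E)-but-2-en-2-yl]-4-(tert-butyldimethylsilyloxy)-3-methyl-3,4-dihydro-2H-pyran-3-ol (butenyl, hydroxyl, silyloxy all cis) | C1=C[C@H](O[Si](C)(C)C(C)(C)C)[C@](C)(O)[C@H](/C(C)=C/C)O1
F12 | step 10 | [6-(tert-butyldimethylsilyloxy)-2,3,5-trimethyl-5-(triethylsilyloxy)cyclohex-3-en-1-yl]methanol | OC[C@@H]1[C@H](C)C(C)=C[C@@](C)(O[Si](CC)(CC)CC)[C@H]1O[Si](C)(C)C(C)(C)C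
F13 | step 10 | 6-(tert-butyldimethylsilyloxy)-1-(hydroxymethyl)-2,3,5-trimethylcyclohex-3-en-5-ol (diol from F12) | OC[C@@H]1[C@H](C)C(C)=C[C@@](C)(O)[C@H]1O[Si](C)(C)C(C)(C)C
F14 | step 10 | C3,C4 osmate ester of F13, hexavalent osmium chelated by TMEDA | OC[C@@H]1[C@H](C)[C@@](C)(O3)[C@@H](O[Os-2]34(=O)(=O)[N+](C)(C)CC[N+]4(C)C)[C@@](C)(O)[C@H]1O[Si](C)(C)C(C)(C)C
F15 | step 10 | tetraol: C7, C3, C4, C5 hydroxyls free, C6 tert-butyldimethylsilyl ether | OC[C@@H]1[C@H](C)[C@@](C)(O)[C@@H](O)[C@@](C)(O)[C@H]1O[Si](C)(C)C(C)(C)C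
F16 | step 10 | tetrakis(trimethylsilyl) ether of F15 | C[Si](C)(C)OC[C@@H]1[C@H](C)[C@@](C)(O[Si](C)(C)C)[C@@H](O[Si](C)(C)C)[C@@](C)(O[Si](C)(C)C)[C@H]1O[Si](C)(C)C(C)(C)C
F17 | step 10 | 6-(tert-butyldimethylsilyloxy)-2,3,5-trimethyl-3,4,5-tris(trimethylsilyloxy)cyclohexane-1-carbaldehyde | O=C[C@@H]1[C@H](C)[C@@](C)(O[Si](C)(C)C)[C@@H](O[Si](C)(C)C)[C@@](C)(O[Si](C)(C)C)[C@H]1O[Si](C)(C)C(C)(C)C
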